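The numbers in the tables were computed for an exercise.

Time is what the autumn run gives us: 50.0 min of readings on a closed flask in which starting material and other conformer stand under held gas.

| setting | autumn | oak | birch |
|---|---|---|---|
| starting material | 1.1 M | 1.6 M | 1.6 M |
| other conformer | 0.80 M | 0.800 M | 1.00 M |
| gas | 200 mM (held) | 200 mM (held) | 200 mM (held) |
| remark | run made earlier |  |  |
| time |  | 2.5 h | 2.5 h |

autumn run (percent of the starting material and other conformer together charged)

| time / min | target / % | starting material / % | isomer of the product B / % | isomer of the product A / % |
|---|---|---|---|---|
| 3.00 | 0 | 59 | 0 | 1 |
| 8.00 | 0 | 55 | 0 | 5 |
| 15.0 | 1 | 57 | 0 | 14 |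
| 25.0 | 1 | 51 | 0 | 24 |
| 30.0 | 2 | 52 | 0 | 24 |
| 40.0 | 0 | 51 | 0 | 36 |
| 50.0 | 0 | 50 | 0 | 45 |

(each reading ± 2 percentage points)

- what was read earlier has a scatter of 2 percentage points, one standard deviation
- at the start none of the gas is in solution
- a reading of starting material is of its free form alone

- which of these there is most of at the end, counted by the starting material in it, oak (isomer of the product A / target / starting material / isomer of the product B)
- which of these there is most of at the end, counted by the starting material in it, birch (isomer of the product A / target / starting material / isomer of the product B)
- amount of the one of these that there is most of at the end, in percent of the starting material and other conformer together charged, oak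
- amount of the one of these that there is most of at the end, in percent of the starting material and other conformer together charged, birch

Along the autumn run the isomer of the product A climbs in a nearly straight, zero-order line, from 1 % at 3.00 min to 45 % at 50.0 min, which on that charge is a slope of 0.0178 M min⁻¹. Over the same span the starting material reads 59 % falling to 50 %, so we read a feed into the other conformer of 0.00352 min⁻¹, a half-life of 3.28 h.

Now we draw oak, assuming that slope holds there. Its 0.800 M of other conformer by itself lasts 45.0 min. But the starting material feeds more in meanwhile, so we put that time back and get 58.2 min, and going round once more gives 61.6 min. This is the knee: the time at which slope times time equals the charged other conformer plus what the starting material has fed in by then.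

At the knee our oak curve has the isomer of the product A at 45.7 % and starting material at 53.7 %. Beyond it we let the line follow the feed, which is an extrapolation, since the autumn readings stop earlier. Our two oak curves then cross at 81.9 min, and at 2.5 h our reckoning puts the isomer of the product A at 60.7 % in oak and 63.7 % in birch.

The forecast also names isomer of the product A for oak and isomer of the product A for birch, but at 78 % and 75 %, higher than our figures and falling from oak to birch where ours rise: “If starting material then takes over at the saturated rate, nearly everything becomes A”.

The flask gives isomer of the product A at 52.9 % in oak and isomer of the product A at 56.8 % in birch.

    starting material ⇌ other conformer (K = 1.40, k = 0.00320 min⁻¹)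
    starting material + reagent → target (k = 0.150 L mol⁻¹ min⁻¹)
    reagent + other conformer → isomer of the product A (k = 26.0 L mol⁻¹ min⁻¹)
    gas ⇌ reagent, rate k4*(csat - [reagent]) (kL = 0.0890 min⁻¹)
    target ⇌ isomer of the product B (K = 0.240, k = 0.0960 min⁻¹)

Oak's other conformer falls under 2 percent of its charge at 62.3 min, against our knee of 61.6 min; the same reckoning for birch gives 76.5 min, and at 1.25 h birch holds other conformer at 0.675 % of the starting material and other conformer together charged. Oak stands 7.8 percentage points below our level, with 24.7 % target at 2.5 h, and it is not at rest there: 16.6 % starting material remains, and by 25.0 h that is 0 %. In oak the isomer of the product A then gains 2.2 points, reaching 55.2 %, while the target gains 11 points, reaching 36.1 %.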